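**Assumptions (one line):** compounds 1, 2, 6 and 11 are commercial; a telescoped one-pot sequence without isolation is counted as one step; the ligand antipode in Step 4 is the one that gives the (S)-enone (predicted (S)-BINAP by analogy with the Hayashi face model, to be confirmed experimentally).

## Retrosynthetic overview

1. Target ⇒ methyl ester 12 ⇒ Mitsunobu etherification of primary alcohol 10 with umbelliferone.
2. 10 ⇒ exocyclic alkene 9 (OH-directed hydrogenation sets C3-Me) ⇒ ketone 8 (methylenation).
3. 8 ⇒ enone 7 by conjugate methylation (quaternary C1, anti to the isobutenyl group) and hydroxymethylation of the resulting enolate (C2).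
4. 7 ⇒ racemic spirolactone enone 5 by enantioconvergent Rh-catalysed alkenylation with expulsion of the lactone carboxylate (sets C5, erases the spiro centre).
5. 5 ⇒ furan 4 (from HMF) by dearomative Piancatelli rearrangement with spirolactonisation. The cyclopentane is the only ring built (Step 3, from the four furan carbons plus the CH2OH carbon); the transient lactone is opened in Step 4; the coumarin arrives intact.

## Route

**Step 1**
Reactants: 1, 5-(hydroxymethyl)furfural (HMF); 2, malonic acid
Product: 3, (2E)-3-[5-(hydroxymethyl)furan-2-yl]prop-2-enoic acid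
Conditions: pyridine, piperidine (cat.), 90 °C; aq. HCl work-up
Reagents that add atoms: none beyond reactant 2 (malonic acid, OC(=O)CC(=O)O)
Why: Knoevenagel–Doebner condensation with decarboxylation gives the E-acrylic acid; the free CH2OH is tolerated.

**Step 2**
Reactants: 3
Product: 4, 3-[5-(hydroxymethyl)furan-2-yl]propanoic acid
Conditions: H2 (1 atm, stop at 1 equiv), 5% Pd/C, EtOAc, rt
Reagents that add atoms: none
Why: Chemoselective catalytic hydrogenation of the conjugated C=C, which is reduced much faster than the furan ring or the furfurylic C–O bond under these mild conditions.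

**Step 3 (key step)**
Reactants: 4
Product: 5, rac-1-oxaspiro[4.4]non-6-ene-2,8-dione
Conditions: H2O (0.05 M, pH ≈ 4), 140 °C, microwave or flow, 15 min; then TsOH (cat.), CH2Cl2, rt
Reagents that add atoms: water, O (becomes the lactone ring oxygen)
Why: Piancatelli rearrangement: ionisation of the furfuryl alcohol, hydration at C5, ring opening and 4π-conrotatory electrocyclisation turn the furan into 4-hydroxy-4-alkylcyclopent-2-enone, whose tertiary OH lactonises onto the side-chain acid; the spiro centre is racemic but is erased in Step 4.

**Step 4**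
Reactants: 5; 6, (2-methylprop-1-en-1-yl)boronic acid
Product: 7, methyl 3-[(5S)-5-(2-methylprop-1-en-1-yl)-3-oxocyclopent-1-en-1-yl]propanoate
Conditions: [Rh(OH)((S)-BINAP)]2 (3 mol%), dioxane/H2O 10:1, 35 °C; then Et3N, 0 °C; then TMSCHN2, PhMe/MeOH, 0 °C
Reagents that add atoms: reactant 6 (CC(C)=CB(O)O); trimethylsilyldiazomethane, C[Si](C)(C)C=[N+]=[N-] (ester CH3)
Why: Proposed new method: a stereoablative, enantioconvergent Hayashi–Miyaura alkenylation in which the chiral Rh–alkenyl species should attack the same enone face of both enantiomers of 5 (the spiro carbon carries O and CH2, which are sterically similar, so catalyst control should dominate), after which Et3N-induced E1cB loss of the lactone carboxylate destroys the spiro centre and leaves only the new (S) centre; the closest known reactions are Rh/BINAP 1,4-additions of alkenylboronic acids to cyclopentenones and cuprate addition–elimination on 4-acyloxycyclopentenones. Base-free Rh conditions and a weak amine are used so the γ-stereocentre of 7 is not epimerised.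

**Step 5**
Reactants: 7
Product: 8, methyl 3-[(1R,2R,5S)-2-(hydroxymethyl)-1-methyl-5-(2-methylprop-1-en-1-yl)-3-oxocyclopentyl]propanoate
Conditions: Me2CuLi (2.2 equiv), TMSCl, THF, −78 → −30 °C; then 37% aq. HCHO, Yb(OTf)3 (10 mol%), THF, rt
Reagents that add atoms: lithium dimethylcuprate, [Li+].C[Cu-]C (CH3); formaldehyde, C=O (CH2OH)
Why: TMSCl-accelerated Gilman conjugate addition delivers methyl anti to the adjacent isobutenyl group (quaternary C1), and Mukaiyama-type hydroxymethylation of the silyl enol ether occurs on the face away from the side chain and isobutenyl group; C2 is also epimerisable and the shown isomer should be the more stable one.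

**Step 6**
Reactants: 8
Product: 9, methyl 3-[(1R,2R,5S)-2-(hydroxymethyl)-1-methyl-3-methylidene-5-(2-methylprop-1-en-1-yl)cyclopentyl]propanoate
Conditions: Zn, CH2Br2, TiCl4, THF/CH2Cl2, 0 °C → rt
Reagents that add atoms: dibromomethane, BrCBr (=CH2)
Why: Takai–Lombardo methylenation is non-basic (avoids retro-aldol or dehydration of the β-hydroxy ketone), tolerates free OH and does not touch the ester.

**Step 7**
Reactants: 9
Product: 10, methyl 3-[(1R,2R,3S,5S)-2-(hydroxymethyl)-1,3-dimethyl-5-(2-methylprop-1-en-1-yl)cyclopentyl]propanoate
Conditions: H2 (60 bar), [Rh(nbd)(dppb)]BF4 (5 mol%), CH2Cl2, rt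
Reagents that add atoms: none
Why: Hydroxyl-directed homogeneous hydrogenation delivers H2 to the 1,1-disubstituted alkene from the face of the CH2OH group, placing the new methyl trans to it; the undirected trisubstituted isobutenyl alkene should survive.

**Step 8**
Reactants: 10; 11, umbelliferone (7-hydroxycoumarin)
Product: 12, methyl 3-[(1R,2R,3S,5S)-1,3-dimethyl-5-(2-methylprop-1-en-1-yl)-2-{[(2-oxo-2H-chromen-7-yl)oxy]methyl}cyclopentyl]propanoate
Conditions: PPh3, DIAD, THF, 0 °C → rt
Reagents that add atoms: none beyond reactant 11 (Oc1ccc2ccc(=O)oc2c1)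
Why: Mitsunobu etherification of the primary alcohol with the acidic phenol (pKa ≈ 7.7); no stereocentre is involved.

**Step 9**
Reactants: 12
Product: 13, ferulsinaic acid, 3-[(1R,2R,3S,5S)-1,3-dimethyl-5-(2-methylprop-1-en-1-yl)-2-{[(2-oxo-2H-chromen-7-yl)oxy]methyl}cyclopentyl]propanoic acid
Conditions: LiOH, THF/H2O, rt; then 1 M HCl to pH 2
Reagents that add atoms: lithium hydroxide/water, [Li+].[OH-] (O of the CO2H hydroxyl)
Why: Saponification of the methyl ester; any coumarin lactone opened by hydroxide re-closes on acidification because the Z-cinnamate geometry is retained.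

## Compound list

1 | 5-(hydroxymethyl)furfural | O=Cc1ccc(CO)o1 | starting material
2 | malonic acid | OC(=O)CC(=O)O | starting material
3 | (2E)-3-[5-(hydroxymethyl)furan-2-yl]prop-2-enoic acid | OCc1ccc(/C=C/C(=O)O)o1 | intermediate
4 | 3-[5-(hydroxymethyl)furan-2-yl]propanoic acid | OCc1ccc(CCC(=O)O)o1 | intermediate
5 | rac-1-oxaspiro[4.4]non-6-ene-2,8-dione | O=C1CCC2(O1)C=CC(=O)C2 | intermediate
6 | (2-methylprop-1-en-1-yl)boronic acid | CC(C)=CB(O)O | starting material
7 | methyl 3-[(5S)-5-(2-methylprop-1-en-1-yl)-3-oxocyclopent-1-en-1-yl]propanoate | CC(C)=C[C@@H]1CC(=O)C=C1CCC(=O)OC | intermediate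
8 | methyl 3-[(1R,2R,5S)-2-(hydroxymethyl)-1-methyl-5-(2-methylprop-1-en-1-yl)-3-oxocyclopentyl]propanoate | CC(C)=C[C@@H]1CC(=O)[C@@H](CO)[C@]1(C)CCC(=O)OC | intermediate
9 | methyl 3-[(1R,2R,5S)-2-(hydroxymethyl)-1-methyl-3-methylidene-5-(2-methylprop-1-en-1-yl)cyclopentyl]propanoate | CC(C)=C[C@@H]1CC(=C)[C@@H](CO)[C@]1(C)CCC(=O)OC | intermediate
10 | methyl 3-[(1R,2R,3S,5S)-2-(hydroxymethyl)-1,3-dimethyl-5-(2-methylprop-1-en-1-yl)cyclopentyl]propanoate | CC(C)=C[C@@H]1C[C@H](C)[C@@H](CO)[C@]1(C)CCC(=O)OC | intermediate
11 | umbelliferone (7-hydroxy-2H-chromen-2-one) | Oc1ccc2ccc(=O)oc2c1 | starting material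
12 | methyl ester of ferulsinaic acid | CC(C)=C[C@@H]1C[C@H](C)[C@@H](COc2ccc3ccc(=O)oc3c2)[C@]1(C)CCC(=O)OC | intermediate
13 | ferulsinaic acid | CC(C)=C[C@@H]1C[C@H](C)[C@@H](COc2ccc3ccc(=O)oc3c2)[C@]1(C)CCC(=O)O | target

## Summary

**Total steps:** 9. **Longest linear sequence:** 9 (HMF → 13; compounds 2, 6 and 11 are added as commercial partners).

**Stereocentres:** C5 is set in Step 4 (catalyst), C1 in Step 5 (methyl anti to isobutenyl), C2 in Step 5 (face selectivity, thermodynamically reinforced), C3 in Step 7 (OH-directed). None is epimerisable after Step 6.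

**Steps most likely to fail, with a fallback that changes the approach:**

1. **Step 4** (substrate bias from the spiro C–O could erode ee; premature elimination to a cyclopentadienone; hindered β-carbon). Fallback: take chirality from a resolved building block instead. Make 4-hydroxycyclopent-2-enone from furfuryl alcohol (Piancatelli), resolve with a lipase, and run anti-selective isobutenyl-cuprate addition–elimination on the 4-acetoxy enone to get (R)-4-isobutenylcyclopent-2-enone. Then install the propanoate chain by conjugate addition with TMSCl trapping and Saegusa re-oxidation to reach 7.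

2. **Step 5** (methyl addition to a hindered β,β-disubstituted enone; sensitive formaldehyde aldol). Fallback: reverse the order at C2. α-Iodinate 7 (I2, pyridine), Stille-couple with Bu3SnCH2OH to the 2-(hydroxymethyl)enone, then add the methyl cuprate and let C2 be set by thermodynamic protonation.

3. **Step 3** (polymerisation or low yield with a primary, acid-bearing furfuryl alcohol). Fallback: build 5 from the symmetric, non-furan cyclopent-4-ene-1,3-dione by mono 1,2-addition of a propanoate zinc homoenolate to one carbonyl, followed by lactonisation of the resulting tertiary alcohol.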